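**Plan**

- Retrosynthesis: the 4'-O-benzyl and 5-O-methyl groups are cleaved last. The C2=C3 enol of ring C is traced back to a C3 carbinol next to the C4 ketone, and that dihydroflavonol is cut at C3–C4. The ether bond O1–C2 is cut next, leaving a ring-A catechol aldehyde and a ring-B α-bromo acetal.
- Enabling feature: in ring C the C4 carbonyl (on C4a of ring A) and the C3 hydroxyl sit on adjacent carbons. This is an acyloin pattern between an aryl aldehyde on C4a and an aldehyde at C3.
- Forward: ring A receives its fourth oxygen and its formyl group. O1–C2 is made by etherification, the 8-acetate is installed and the acetal is opened. Ring C then closes at C3–C4 by carbene catalysis, oxidation makes it aromatic, and two deprotections finish the route.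
- Stereochemistry: the target has no stereocentre. C2 and C3 of the cyclisation product are racemic, set under substrate control, and both are erased by the oxidation.

Key step: step 8

Remark: all stereogenic intermediates are racemic; compound 13 is drawn as one enantiomer of the trans pair.

**Step 1**
Reactants: 1 4-(benzyloxy)benzaldehyde; 2 (methoxymethyl)triphenylphosphonium chloride
Product: 4 1-(benzyloxy)-4-(2-methoxyethenyl)benzene (E/Z mixture), via (methoxymethylidene)triphenylphosphorane 3 (not isolated)
Conditions: KOtBu, THF, 0 °C; then 1, 0 °C to rt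
Reagents that add atoms: none
Why: Wittig olefination with the non-stabilised methoxymethylene ylide should homologate the aryl aldehyde to the enol ether, whose geometry is irrelevant because the double bond is consumed in step 2.

**Step 2**
Reactants: 4 1-(benzyloxy)-4-(2-methoxyethenyl)benzene
Product: 5 1-(benzyloxy)-4-(1-bromo-2,2-dimethoxyethyl)benzene (racemic)
Conditions: NBS, MeOH (5 equiv), CH2Cl2, −40 °C to 0 °C
Reagents that add atoms: N-bromosuccinimide, O=C1CCC(=O)N1Br; methanol, CO
Why: Bromo-alkoxylation of an enol ether should place bromine on the nucleophilic benzylic carbon while methanol traps the oxocarbenium ion, giving the racemic α-bromo acetal.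

**Step 3**
Reactants: 6 2-hydroxy-4,6-dimethoxybenzaldehyde
Product: 8 3,5-dimethoxybenzene-1,2-diol, via 2-hydroxy-4,6-dimethoxyphenyl formate 7 (not isolated)
Conditions: H2O2 (30% aq.), H2SO4 (cat.), MeOH, rt
Reagents that add atoms: hydrogen peroxide, OO
Why: In this acid-catalysed Dakin oxidation the peroxide adduct of the formyl group should rearrange by migration of the electron-rich aryl group (Baeyer–Villiger type) and the formate is methanolysed in the same pot, the acidic medium keeping the catechol from autoxidation.

**Step 4**
Reactants: 8 3,5-dimethoxybenzene-1,2-diol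
Product: 9 2,3-dihydroxy-4,6-dimethoxybenzaldehyde
Conditions: MgCl2 (anhydrous), Et3N, (CH2O)n, MeCN, reflux, Ar; then 1 M HCl
Reagents that add atoms: paraformaldehyde (as formaldehyde), C=O
Why: In the Casnati–Skattebøl magnesium-mediated ortho-formylation the magnesium phenoxide should deliver formaldehyde to the only free ortho position (C6 of the catechol) and a second formaldehyde accepts hydride, while the other open position is para to a hydroxyl and is not reached by this chelate-directed process.

**Step 5**
Reactants: 9 2,3-dihydroxy-4,6-dimethoxybenzaldehyde; 5 1-(benzyloxy)-4-(1-bromo-2,2-dimethoxyethyl)benzene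
Product: 10 2-{1-[4-(benzyloxy)phenyl]-2,2-dimethoxyethoxy}-3-hydroxy-4,6-dimethoxybenzaldehyde (racemic)
Conditions: K2CO3 (1.0 equiv), DMF, 50 °C, Ar
Reagents that add atoms: none
Why: In this Williamson etherification of the catechol mono-anion, one equivalent of carbonate should deprotonate only the more acidic hydroxyl, the one ortho to and conjugated with the formyl group, and that phenoxide displaces the benzylic bromide activated by the para-benzyloxy group.

**Step 6**
Reactants: 10 2-{1-[4-(benzyloxy)phenyl]-2,2-dimethoxyethoxy}-3-hydroxy-4,6-dimethoxybenzaldehyde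
Product: 11 2-{1-[4-(benzyloxy)phenyl]-2,2-dimethoxyethoxy}-3-formyl-4,6-dimethoxyphenyl acetate (racemic)
Conditions: Ac2O, pyridine, DMAP (cat.), CH2Cl2, 0 °C to rt
Reagents that add atoms: acetic anhydride, CC(=O)OC(C)=O
Why: DMAP-catalysed acyl transfer should acetylate the single remaining phenol, while the acetal, the aldehyde and the benzyl ether are inert.

**Step 7**
Reactants: 11 2-{1-[4-(benzyloxy)phenyl]-2,2-dimethoxyethoxy}-3-formyl-4,6-dimethoxyphenyl acetate
Product: 12 2-{1-[4-(benzyloxy)phenyl]-2-oxoethoxy}-3-formyl-4,6-dimethoxyphenyl acetate (racemic)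
Conditions: TFA–H2O (10:1), CH2Cl2, 0 °C; used crude
Reagents that add atoms: water, O
Why: Acid-catalysed acetal hydrolysis at low temperature should free the aliphatic aldehyde while the hindered aryl acetate, the benzyl ether and the aryl aldehyde persist, and the enolisable dialdehyde is taken on without purification.

**Step 8**
Reactants: 12 2-{1-[4-(benzyloxy)phenyl]-2-oxoethoxy}-3-formyl-4,6-dimethoxyphenyl acetate
Product: 13 rac-(2R,3R)-2-[4-(benzyloxy)phenyl]-3-hydroxy-5,7-dimethoxy-4-oxo-3,4-dihydro-2H-chromen-8-yl acetate (trans)
Conditions: 2-(pentafluorophenyl)-6,7-dihydro-5H-pyrrolo[2,1-c][1,2,4]triazol-2-ium tetrafluoroborate (20 mol %), iPr2NEt (20 mol %), toluene (0.02 M), rt, Ar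
Reagents that add atoms: none
Why: Proposed new method: the triazolylidene released by the amine adds to the ring-A formyl group, proton transfer gives the Breslow amino enol that acts as a C4 acyl anion, and this attacks the tethered C3 aldehyde, after which proton transfer and loss of the carbene leave the 3-hydroxy-4-ketone; the closest known reaction type is the triazolium-catalysed intramolecular crossed aldehyde–ketone benzoin of 2-(2-oxoalkoxy)benzaldehydes to 3-hydroxychroman-4-ones, from which this case differs in that the acceptor is itself an aldehyde. Ring C closes in a 6-exo-trig mode, the new C3–C4 bond lying in the ring and the attacked C3=O outside it. C2 is carried over racemic from 12 and the new C3 carbinol is expected trans to the C2 aryl group under substrate control (both substituents equatorial, and the α-ketol can equilibrate), although neither centre outlives step 9. The step needs the carbene to engage the aromatic rather than the α-aryloxy aliphatic aldehyde, whose Breslow intermediate could expel the ring-A aryloxide in an internal redox, and it needs ring closure to outrun intermolecular benzoin and base-mediated aldol closure from C2. The α-branching of the aliphatic aldehyde, the readiness of ortho-alkoxybenzaldehydes to form carbene adducts, an electron-poor N-pentafluorophenyl carbene that adds reversibly and promotes aryloxide loss poorly, a hindered amine in catalytic amount and high dilution are relied on for this. Should the aliphatic aldehyde nevertheless serve as donor and close, the regioisomeric 4-hydroxy-3-ketone results, and step 9 takes it to the same dione 14.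

**Step 9**
Reactants: 13 rac-(2R,3R)-2-[4-(benzyloxy)phenyl]-3-hydroxy-5,7-dimethoxy-4-oxo-3,4-dihydro-2H-chromen-8-yl acetate
Product: 15 2-[4-(benzyloxy)phenyl]-3-hydroxy-5,7-dimethoxy-4-oxo-4H-chromen-8-yl acetate, via chroman-3,4-dione 14 (not isolated)
Conditions: Dess–Martin periodinane (1.2 equiv), CH2Cl2, 0 °C to rt
Reagents that add atoms: none
Why: Dess–Martin oxidation of the α-ketol should give the 2-arylchroman-3,4-dione, which enolises across C2–C3 to the aromatic 3-hydroxy-4-pyranone, so that both stereocentres and any cis or regioisomeric acyloin converge on one flavonol.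

**Step 10**
Reactants: 15 2-[4-(benzyloxy)phenyl]-3-hydroxy-5,7-dimethoxy-4-oxo-4H-chromen-8-yl acetate
Product: 16 3-hydroxy-2-(4-hydroxyphenyl)-5,7-dimethoxy-4-oxo-4H-chromen-8-yl acetate
Conditions: H2 (1 atm), 10% Pd/C, EtOAc–THF, rt
Reagents that add atoms: none
Why: Catalytic hydrogenolysis should cleave the benzyl aryl ether under neutral conditions that leave the aromatic pyranone, the acetate and the methyl ethers untouched.

**Step 11**
Reactants: 16 3-hydroxy-2-(4-hydroxyphenyl)-5,7-dimethoxy-4-oxo-4H-chromen-8-yl acetate
Product: 17 3,5-dihydroxy-2-(4-hydroxyphenyl)-7-methoxy-4-oxo-4H-chromen-8-yl acetate (pollenitin 8-acetate)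
Conditions: BCl3 (1 M in CH2Cl2, 5 equiv), CH2Cl2, −78 °C to 0 °C; then H2O
Reagents that add atoms: none
Why: In this chelation-controlled Lewis-acid demethylation boron should bind the C4 carbonyl and the peri 5-methoxy oxygen so that chloride removes only that methyl group, the 7-methoxy group lacking such a six-membered chelate and the aryl acetate resisting BCl3 at low temperature.

**Compound list**

1 | 4-(benzyloxy)benzaldehyde | O=Cc1ccc(OCc2ccccc2)cc1 | starting material
2 | (methoxymethyl)triphenylphosphonium chloride | COC[P+](c1ccccc1)(c1ccccc1)c1ccccc1.[Cl-] | starting material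
3 | (methoxymethylidene)triphenylphosphorane | COC=P(c1ccccc1)(c1ccccc1)c1ccccc1 | intermediate (not isolated)
4 | 1-(benzyloxy)-4-(2-methoxyethenyl)benzene (E/Z mixture) | COC=Cc1ccc(OCc2ccccc2)cc1 | intermediate
5 | 1-(benzyloxy)-4-(1-bromo-2,2-dimethoxyethyl)benzene (racemic) | COC(OC)C(Br)c1ccc(OCc2ccccc2)cc1 | intermediate
6 | 2-hydroxy-4,6-dimethoxybenzaldehyde | COc1cc(O)c(C=O)c(OC)c1 | starting material
7 | 2-hydroxy-4,6-dimethoxyphenyl formate | COc1cc(O)c(OC=O)c(OC)c1 | intermediate (not isolated)
8 | 3,5-dimethoxybenzene-1,2-diol | COc1cc(O)c(O)c(OC)c1 | intermediate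
9 | 2,3-dihydroxy-4,6-dimethoxybenzaldehyde | COc1cc(OC)c(O)c(O)c1C=O | intermediate
10 | 2-{1-[4-(benzyloxy)phenyl]-2,2-dimethoxyethoxy}-3-hydroxy-4,6-dimethoxybenzaldehyde (racemic) | COc1cc(OC)c(O)c(OC(C(OC)OC)c2ccc(OCc3ccccc3)cc2)c1C=O | intermediate
11 | 2-{1-[4-(benzyloxy)phenyl]-2,2-dimethoxyethoxy}-3-formyl-4,6-dimethoxyphenyl acetate (racemic) | COc1cc(OC)c(OC(C)=O)c(OC(C(OC)OC)c2ccc(OCc3ccccc3)cc2)c1C=O | intermediate
12 | 2-{1-[4-(benzyloxy)phenyl]-2-oxoethoxy}-3-formyl-4,6-dimethoxyphenyl acetate (racemic) | COc1cc(OC)c(OC(C)=O)c(OC(C=O)c2ccc(OCc3ccccc3)cc2)c1C=O | intermediate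
13 | rac-(2R,3R)-2-[4-(benzyloxy)phenyl]-3-hydroxy-5,7-dimethoxy-4-oxo-3,4-dihydro-2H-chromen-8-yl acetate (trans, one enantiomer drawn) | COc1cc(OC)c2C(=O)[C@H](O)[C@@H](c3ccc(OCc4ccccc4)cc3)Oc2c1OC(C)=O | intermediate
14 | 2-[4-(benzyloxy)phenyl]-5,7-dimethoxy-3,4-dioxo-3,4-dihydro-2H-chromen-8-yl acetate (racemic) | COc1cc(OC)c2C(=O)C(=O)C(c3ccc(OCc4ccccc4)cc3)Oc2c1OC(C)=O | intermediate (not isolated)
15 | 2-[4-(benzyloxy)phenyl]-3-hydroxy-5,7-dimethoxy-4-oxo-4H-chromen-8-yl acetate | COc1cc(OC)c2c(=O)c(O)c(-c3ccc(OCc4ccccc4)cc3)oc2c1OC(C)=O | intermediate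
16 | 3-hydroxy-2-(4-hydroxyphenyl)-5,7-dimethoxy-4-oxo-4H-chromen-8-yl acetate | COc1cc(OC)c2c(=O)c(O)c(-c3ccc(O)cc3)oc2c1OC(C)=O | intermediate
17 | 3,5-dihydroxy-2-(4-hydroxyphenyl)-7-methoxy-4-oxo-4H-chromen-8-yl acetate (pollenitin 8-acetate) | COc1cc(O)c2c(=O)c(O)c(-c3ccc(O)cc3)oc2c1OC(C)=O | target

**Step count**

Total: 11 steps. Longest linear sequence: 9 steps (steps 3 to 11 from 6; the ring-B branch through steps 1, 2 and 5 to 11 is equally long).

**Steps most likely to fail**

1. Step 8. The carbene may form its Breslow intermediate on the aliphatic aldehyde and expel the ring-A aryloxide, ending in acyl transfer and loss of the tether. Alternatively the electron-rich, doubly ortho-substituted aryl aldehyde may react so slowly that aldol closure from C2 or oligomerisation takes over. The fallback sets out from 12 and forms the same C3–C4 bond reductively. Samarium diiodide (SmI2, t-BuOH, THF, −78 °C) should reduce the conjugated aryl aldehyde to its ketyl, which adds to the aliphatic aldehyde in a pinacol cyclisation. This would give the diol 2-[4-(benzyloxy)phenyl]-3,4-dihydroxy-5,7-dimethoxy-3,4-dihydro-2H-chromen-8-yl acetate F1. Swern oxidation of both carbinols ((COCl)2, DMSO, Et3N, CH2Cl2, −78 °C to rt) would give dione 14, which enolises in the presence of the amine. The route is rejoined at 15.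

2. Step 5. Site selection between the two catechol oxygens may be incomplete, and substitution at a hindered benzylic carbon next to an acetal may be slow enough for solvolysis of the bromide to compete. The fallback sets out from 9 and 4 and makes the ether by redox condensation with the acetate already in place. Mono-acetylation of 9 (Ac2O 1.0 equiv, Et3N, CH2Cl2, −20 °C) should settle the acetyl group on O3, where the 2-hydroxyl keeps its hydrogen bond to the formyl oxygen. This gives 3-formyl-2-hydroxy-4,6-dimethoxyphenyl acetate F2. Epoxidation of enol ether 4 in methanol (mCPBA, MeOH, 0 °C) should give 1-[4-(benzyloxy)phenyl]-2,2-dimethoxyethan-1-ol F3. Mitsunobu etherification of F2 with F3 (PPh3, DIAD, toluene, 0 °C to rt) would give 11 directly, bypassing 10 and step 6.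

3. Step 4. The catechol may bind magnesium as a chelate that does not pass formaldehyde on to the ring, or may be lost to oxidation and hydroxymethyl oligomerisation. The fallback sets out from 8 and introduces the formyl group by directed metalation. Protection (MOMCl, iPr2NEt, CH2Cl2) should give 1,2-bis(methoxymethoxy)-3,5-dimethoxybenzene F4. Lithiation (n-BuLi, TMEDA, THF, −20 °C to 0 °C) is expected between the methoxymethoxy and methoxy groups, the former being the stronger director. Quenching with DMF gives 2,3-bis(methoxymethoxy)-4,6-dimethoxybenzaldehyde F5. Cleavage of both acetals (HCl, MeOH, rt) returns to the route at 9.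

**Further compounds**

F1 | step 8 | 2-[4-(benzyloxy)phenyl]-3,4-dihydroxy-5,7-dimethoxy-3,4-dihydro-2H-chromen-8-yl acetate (racemic diastereomer mixture) | COc1cc(OC)c2C(O)C(O)C(c3ccc(OCc4ccccc4)cc3)Oc2c1OC(C)=O
F2 | step 5 | 3-formyl-2-hydroxy-4,6-dimethoxyphenyl acetate | COc1cc(OC)c(OC(C)=O)c(O)c1C=O
F3 | step 5 | 1-[4-(benzyloxy)phenyl]-2,2-dimethoxyethan-1-ol (racemic) | COC(OC)C(O)c1ccc(OCc2ccccc2)cc1
F4 | step 4 | 1,2-bis(methoxymethoxy)-3,5-dimethoxybenzene | COc1cc(OCOC)c(OCOC)c(OC)c1
F5 | step 4 | 2,3-bis(methoxymethoxy)-4,6-dimethoxybenzaldehyde | COCOc1c(OCOC)c(OC)cc(OC)c1C=O
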